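**Retrosynthetic overview**

- The target is acyclic and its C2–C20 chain (C1 = ester carbonyl) is an unbranched polymethylene chain with no functionality. The C5–C6 sp3–sp3 bond can therefore be made by combining two primary alkyl radicals.
- C1–C5 comes from adipic acid (1), mono-esterified with benzyl alcohol (2) to benzyl hydrogen adipate (3). C6–C20 comes from palmitic acid (4).
- Co-electrolysis of 3 and 4 gives the 4-(benzyloxycarbonyl)butyl radical (5) and the pentadecyl radical (6), which combine to benzyl eicosanoate (7) with loss of two CO2.
- No ring is formed; the benzene ring is bought in 2. No stereocentre is present.

Key step: step 2

Assumption: the target has no stereogenic element, so "single enantiomer" is taken to mean the single constitution shown.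

**Step 1**
Reactants: 1 adipic acid (3 equiv); 2 benzyl alcohol (1 equiv)
Product: 3 benzyl hydrogen adipate
Conditions: TsOH·H2O (2 mol %), toluene, reflux, Dean–Stark; cool and filter off excess 1; extract into aq NaHCO3, acidify, extract into EtOAc, wash with water
Reagents that add atoms: none
Why: Fischer esterification with azeotropic water removal; the excess of diacid biases the statistical mixture towards the half-ester, and the neutral diester, the acidic half-ester and the water-soluble diacid are separated by filtration and acid–base extraction.

**Step 2**
Reactants: 3 benzyl hydrogen adipate (1 equiv); 4 palmitic acid (3 equiv)
Product: 7 benzyl eicosanoate, via 4-(benzyloxycarbonyl)butyl radical 5 (not isolated), via pentadecyl radical 6 (not isolated)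
Conditions: Et3N (ca. 0.1 equiv per CO2H), MeOH, 45–50 °C, undivided cell, smooth Pt anode, Pt cathode, constant current ca. 0.25 A cm−2, stopped when 3 is consumed and acid is still present; AcOH, evaporate, short basic alumina pad, SiO2 (hexane, then hexane/EtOAc)
Reagents that add atoms: none
Why: At the platinum anode at high current density each carboxylate is oxidised by one electron and the acyloxy radical loses CO2, so 3 gives the primary radical 5 and 4 gives the primary radical 6, which combine in the electrode layer to form the C5–C6 sp3–sp3 bond of 7. The closest known reaction type is the mixed (crossed) Kolbe electrolysis of a dicarboxylic acid half-ester with a fatty acid, the classical electrochemical chain extension of fatty esters. No ring is closed and no stereocentre is created, so neither a closure mode nor a stereocontrol element is involved. The first selectivity needed is cross- over homo-coupling, which is purely statistical and is pushed towards 7 (based on 3) by the threefold excess of cheap 4; the homodimers triacontane and dibenzyl sebacate should elute before and after 7 on silica. The second is radical coupling over further oxidation to a cation, secured because 5 and 6 are unstabilised primary radicals without branching or an α-heteroatom, generated on smooth platinum in weakly acidic methanol. The benzyl ester lies four carbons from the radical centre and should not be discharged beneath the carboxylate layer, and triethylamine with acid always in excess keeps alkoxide out of the medium so that the benzyl ester is not exchanged for a methyl ester.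

**Compound list**

1 | adipic acid (hexanedioic acid) | OC(=O)CCCCC(=O)O | starting material
2 | benzyl alcohol | OCc1ccccc1 | starting material
3 | benzyl hydrogen adipate (6-(benzyloxy)-6-oxohexanoic acid) | OC(=O)CCCCC(=O)OCc1ccccc1 | intermediate
4 | palmitic acid (hexadecanoic acid) | CCCCCCCCCCCCCCCC(=O)O | starting material
5 | 4-(benzyloxycarbonyl)butyl radical | [CH2]CCCC(=O)OCc1ccccc1 | intermediate
6 | pentadecyl radical | [CH2]CCCCCCCCCCCCCC | intermediate
7 | benzyl eicosanoate (phenylmethyl icosanoate) | CCCCCCCCCCCCCCCCCCCC(=O)OCc1ccccc1 | target

**Step count**

Total steps: 2. Longest linear sequence: 2 steps (1 → 3 → 7).

**Steps most likely to fail**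

The route has only two steps, so both are ranked.

1. Step 2. Three processes may limit it:
   - statistical homo-coupling that consumes 3;
   - coating of the anode by a waxy hydrocarbon film, with a rise in cell voltage and drift to the two-electron (carbocation) pathway;
   - slow exchange of the benzyl ester with methanol if the medium turns basic.

   Fallback: a polar construction of the same C5–C6 bond, setting out from 2 and returning at 7. Compound 2 is esterified with commercial 5-bromopentanoic acid (TsOH cat., toluene, Dean–Stark) to benzyl 5-bromopentanoate F1. Commercial 1-bromopentadecane is converted with magnesium in THF into pentadecylmagnesium bromide F2. F2 is added slowly to F1 in THF/NMP at 0–20 °C with Li2CuCl4 (3 mol %). This copper-catalysed Grignard–alkyl bromide coupling tolerates ester groups and should give 7.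

2. Step 1. Over-esterification to the diester and incomplete separation of diacid, half-ester and diester may leave 3 impure; any diacid carried forward would give oligomeric coupling products in step 2.

   Fallback: desymmetrisation through the cyclic anhydride, setting out from 1 and returning at 3. Compound 1 is heated in acetic anhydride, the acetic acid is distilled off, and the polymeric anhydride is depolymerised by vacuum distillation to monomeric oxepane-2,7-dione F3. F3 is opened at once with 2 (1 equiv, cat. DMAP, toluene, rt to 60 °C). Each ring can take up only one molecule of alcohol, so 3 should form without diester.

**Further compounds**

F1 | step 2 | benzyl 5-bromopentanoate | O=C(CCCCBr)OCc1ccccc1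
F2 | step 2 | pentadecylmagnesium bromide | CCCCCCCCCCCCCCC[Mg]Br
F3 | step 1 | oxepane-2,7-dione (monomeric adipic anhydride) | O=C1CCCCC(=O)O1
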